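# Larreantin by anodic quinone methide cyclisation of a diaryl butanone: synthesis design

## The problem

Larreantin is a 2-methoxy-1,4-naphthoquinone whose carbocyclic ring (ring B, C4a–C8a) carries on three adjacent carbons a 4-hydroxy-3-methoxybenzyl group (C6, through the methylene here called C9), a methyl group (C7) and a 4-hydroxy-3-methoxyphenyl group (C8, peri to the C1 carbonyl), so that only C5 bears hydrogen. The target has no stereocentre, so the task is one of connectivity: the order benzyl/methyl/aryl around ring B and the methoxy group at C2 and not at C3. Any sp3 centres that a ring-B construction passes through (C6, C7, C8) are disposable, and none has to be controlled or has to control another. Three parts are fragile: the methoxyquinone, a vinylogous ester and an oxidant that is sensitive to nucleophiles, base and reductants; the two free guaiacol units, which are easily oxidised; and the doubly benzylic C9 methylene. The quinone therefore has to appear late, and the phenols must be masked whenever an oxidant is used. The enabling feature is that C8 is the benzylic carbon of a para-hydroxyphenyl group, so that two-electron oxidation of that phenol turns C8 into the electrophilic end of a para-quinone methide. This carbon can be placed opposite C8a of a 2,4,5-trimethoxyphenyl ring whose oxygen pattern already maps onto C1, C2 and C4 of the oxygenated ring (ring A). The catch is twofold: C6 carries a second aryl-bearing arm whose ring could capture the same electrophile in an equally six-membered closure, and the two guaiacyl phenols have to be told apart.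

## Retrosynthesis

**Quinone last (25 from 24 from 23).** The two phenols are unveiled in the final operation from diacetate 24. The C1 and C4 carbonyls of 24 are traced back to methyl ethers in trimethoxynaphthalene 23. Cutting the two C=O bonds, instead of annulating a quinone ring, lets ring A be bought as a trimethoxyphenyl unit. Because C1 and C4 both become carbonyls, the methoxy group left at C2 needs no regiochemical decision. The forward step asks that tetravalent cerium oxidise the tri-ether ring and not the guaiacyl rings or C9, which is why both phenols are acetates in 23.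

**C9 carried as a carbonyl (23 from 22).** No skeletal bond is cut here; the C9 methylene is taken back to the diaryl ketone 22. This is the one deliberate detour of the plan. The carbonyl does three things:
- it is the handle by which the C9 aryl ring is attached;
- it switches that ring off as a nucleophile during ring closure;
- it means there is no doubly benzylic C–H at C9 while the quinone oxidant of the aromatisation step is present.

The price is one ionic hydrogenation of an electron-rich diaryl ketone.

**Aromatisation (22 from 21 from 19).** Ring B of 22 is taken back to the tetralin 21, so that C5–C8 can be made as sp3 carbons and dehydrogenated. The three stereocentres of 21 vanish in that step, so diastereomer mixtures are acceptable from the first C–C bond onward. Diacetate 21 comes from the cyclisation product 19 by one-flask silyl-to-acetyl exchange through bis-phenol 20.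

**Key disconnection, C8–C8a (19 from 17 through 18).** Cutting C8–C8a opens ring B to the acyclic ketone 17, with quinone methide 18 as the reactive form.
- Against a C4a–C5 closure, this cut needs no leaving group or carbonyl at the reacting carbon: the free phenol is the only handle, and 17 is an open chain reachable by enolate and organometallic chemistry.
- The forward reaction must oxidise only the free phenol and must let only the trimethoxyphenyl ring capture C8.
- Had C9 been a methylene carrying an ether-protected guaiacyl ring, the position of that ring para to its methoxy group would be at least as nucleophilic as C8a (which is ortho to one methoxy group and flanked on both sides) and would close an equally six-membered ring. The C9 ketone removes this ambiguity.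

**C5–C6 by enolate alkylation (17 from 16 from 11 + 14).** The phenol of 17 is released from benzyl ether 16 by hydrogenolysis. In 16 the 2,4,5-trimethoxybenzyl group is cut off at C5–C6, giving ketone 11 (which can enolise only toward C6) and benzylic chloride 14, made from aldehyde 12 through alcohol 13.

The neighbouring cut, C4a–C5 by Friedel–Crafts acylation, was rejected. The acylating chain would carry two electron-rich arenes placed for tetralone or indanone formation, and the resulting C5 carbonyl would have to be deoxygenated through a benzylic cation that the same arenes can capture.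

**C9–aryl and C7–C8 (11 from 7 + 9; 7 from 6 from 2 + 3).** Ketone 11 is cut at the C9–aryl bond into Weinreb amide 7 and aryl bromide 9 (through aryllithium 10). Bromide 9 is the triisopropylsilyl ether of commercial phenol 8. Amide 7 comes from ester 6, whose C7–C8 bond is cut to methyl crotonate 3 and the benzylic Grignard reagent 4 derived from chloride 2 and ultimately from commercial alcohol 1; silyl ketene acetal 5 is the primary adduct.

The protecting groups follow from the key step:
- benzyl sits on the ring that must be a free phenol in 17 and is removed by hydrogenolysis;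
- triisopropylsilyl sits on the C9 ring, survives organolithium, enolate and electrolysis conditions, and is exchanged for acetate only after ring closure.

## Roads not taken

Alternative 1: ring B bought as a benzene and decorated. The cut is through the C7–CH3 and C8–aryl bonds of a benzoate. Under Catellani-type palladium/norbornene relay catalysis (palladium diacetate, a furylphosphine, K2CO3), three components should combine to biaryl ester A4: methyl 4-[4-(benzyloxy)-3-methoxybenzyl]-2-iodobenzoate A1, iodomethane A2 and 4-(benzyloxy)-3-methoxyphenylboronic acid A3. The methyl group of A2 enters at the C–H ortho to iodine and the aryl group of A3 at the former C–I carbon.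
- Merits: two bonds in one convergent operation; no stereoisomers, no competing ring closure and no dehydrogenation; the benzyl/methyl/aryl order is fixed by the mechanism.
- Weak points: the C–H to be methylated by A2 is buttressed by the neighbouring benzyl group; the terminating coupling has to occur at a carbon flanked by an ester and the new methyl group; direct coupling of A1 with A3 without the relay is a built-in competitor.
- Main shortfall: A4 is only a benzene. All of ring A (C1–C4 with the C2 methoxy group and both carbonyls) still has to be annulated onto the ester carbon and the adjacent C–H, with a regiochemical question that the chosen plan does not have.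
- Comparison: for ring B this road is cleaner than the chosen one and involves no unproven step. The chosen plan sets against it that 19 already contains every carbon and oxygen of the target, with ring A supplied by the commercial aldehyde 12.

Alternative 2: C4a–C5 cut, ring B formed already aromatic. SnCl4 would ionise the tertiary carbinol A5, (4-benzyloxy-3-methoxyphenyl)(2,3,5-trimethoxyphenyl)[2,2-dichloro-3-(4-benzyloxy-3-methoxybenzyl)-1-methylcyclopropyl]methanol. The cyclopropylcarbinyl cation opens to a chlorine-stabilised cation at C5, the trimethoxyphenyl ring captures it through C4a, and loss of HCl gives 5-chloronaphthalene A6.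
- Merits: the naphthalene is formed directly; the attacking position C4a is para to one methoxy group and ortho to another, so it is a better nucleophile than C8a in the chosen plan. This is a real advantage.
- Weak points: both aryl groups sit on C8, and which one closes onto C5 is decided by the geometry of the C7=C8 bond created on ring opening; the guaiacyl ring also has a position para to a methoxy group. A5 is a fully substituted gem-dichlorocyclopropyl carbinol that needs a long, stereochemically defined preparation. The chlorine at C5 of A6 must be removed in an extra step, and the two benzyl ethers must still be carried through the quinone oxidation.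
- Comparison: the chosen plan has the weaker nucleophile and needs a dehydrogenation, but its precursor 17 is an open-chain ketone, the competing arene is switched off by a carbonyl instead of by alkene geometry, and nothing has to be removed from C5.

Alternative 3: ring A removed instead (C8a–C1, C1–C2, C3–C4, C4–C4a). Irradiation of diazo ketone A7, 2-diazo-1-[2-(4-benzyloxy-3-methoxyphenyl)-4-(4-benzyloxy-3-methoxybenzyl)-3-methylphenyl]ethanone, with methoxyacetylene A8 should give naphthol A9. The sequence is Wolff rearrangement to the aryl ketene, [2+2] addition of A8, ring opening of the cyclobutenone and six-electron closure onto the one free ortho position. A9 has hydroxyl at C4, methoxy at C2 and hydrogen at C1 in target numbering.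
- Merits: the methoxy regiochemistry is dictated by the polarity of the ynol ether A8; ring B is aromatic throughout; only one mild oxidation of a naphthol with a free para position is needed to reach the quinone. That end game is gentler than the cerium oxidation of a tri-ether in the chosen plan.
- Weak points: the crowded ring B is not made by this strategy at all. A7 would itself have to come from an ester such as A4, so the hard part is only moved elsewhere. The diazo ketone A7 must be made from a hindered ortho-aryl benzoic acid derivative, A8 is volatile and labile, and the ketene cycloaddition takes place next to an ortho aryl group.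
- Comparison: better for ring A, silent on ring B, and longer overall once ring B is accounted for. The chosen plan builds ring B from simple acyclic pieces and pays with a harsher oxidation to the quinone.

Key step: step 10

Assumption: the sp3 centres C6, C7 and C8 are carried as mixtures of racemic diastereomers because step 12 removes all three, so SMILES strings are written without stereodescriptors.

## Route

Step 1
Reactants: 1 4-(benzyloxy)-3-methoxybenzyl alcohol
Product: 2 4-(benzyloxy)-3-methoxybenzyl chloride
Conditions: SOCl2, CH2Cl2, 0 °C → rt
Reagents that add atoms: thionyl chloride, O=S(Cl)Cl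
Why: Chlorination of a benzylic alcohol through its chlorosulfite; the aryl benzyl ether is inert and the chloride is the precursor of the benzylic Grignard reagent.

Step 2
Reactants: 2 4-(benzyloxy)-3-methoxybenzyl chloride; 3 methyl (E)-but-2-enoate (methyl crotonate)
Product: 6 methyl 4-[4-(benzyloxy)-3-methoxyphenyl]-3-methylbutanoate (racemic), via benzylic Grignard reagent 4 (not isolated), via silyl ketene acetal 5 (not isolated)
Conditions: Mg, THF, 0 °C (slow addition of 2); then 3, CuI (10 mol %), Me3SiCl, THF, −78 → −20 °C; aq. NH4Cl
Reagents that add atoms: none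
Why: Copper-catalysed conjugate addition of a Grignard reagent to an enoate, accelerated by Me3SiCl, which traps the enolate as 5 and is lost on work-up. The C7 stereocentre is formed racemic and is erased in step 12.

Step 3
Reactants: 6 methyl 4-[4-(benzyloxy)-3-methoxyphenyl]-3-methylbutanoate
Product: 7 4-[4-(benzyloxy)-3-methoxyphenyl]-N-methoxy-N,3-dimethylbutanamide (racemic)
Conditions: MeNH(OMe)·HCl, iPrMgCl, THF, −20 → 0 °C
Reagents that add atoms: N,O-dimethylhydroxylamine hydrochloride, CNOC.Cl
Why: Direct aminolysis of an unhindered methyl ester by the chloromagnesium amide of N,O-dimethylhydroxylamine (Weinreb amide formation); the benzyl ether is untouched.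

Step 4
Reactants: 8 4-bromo-2-methoxyphenol
Product: 9 (4-bromo-2-methoxyphenoxy)triisopropylsilane
Conditions: iPr3SiCl, imidazole, DMF, rt
Reagents that add atoms: chlorotriisopropylsilane, CC(C)[Si](Cl)(C(C)C)C(C)C
Why: Standard silylation of a phenol; the bulky triisopropylsilyl ether is chosen because it must survive aryllithium formation, enolate chemistry and the base-containing electrolysis even when it sits para to a ketone.

Step 5
Reactants: 9 (4-bromo-2-methoxyphenoxy)triisopropylsilane; 7 4-[4-(benzyloxy)-3-methoxyphenyl]-N-methoxy-N,3-dimethylbutanamide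
Product: 11 4-[4-(benzyloxy)-3-methoxyphenyl]-1-[3-methoxy-4-(triisopropylsilyloxy)phenyl]-3-methylbutan-1-one (racemic), via aryllithium 10 (not isolated)
Conditions: 9, nBuLi, THF, −78 °C; then 7, −78 → 0 °C; aq. NH4Cl
Reagents that add atoms: none
Why: Bromine–lithium exchange followed by acylation of the aryllithium with the Weinreb amide (Weinreb ketone synthesis); the chelated tetrahedral adduct prevents a second addition. This forms the C9–aryl bond and installs the carbonyl that later deactivates this ring.

Step 6
Reactants: 12 2,4,5-trimethoxybenzaldehyde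
Product: 13 2,4,5-trimethoxybenzyl alcohol
Conditions: NaBH4, MeOH, 0 °C
Reagents that add atoms: none
Why: Borohydride reduction of an aromatic aldehyde.

Step 7
Reactants: 13 2,4,5-trimethoxybenzyl alcohol
Product: 14 2,4,5-trimethoxybenzyl chloride
Conditions: SOCl2, pyridine, CH2Cl2, −10 → 0 °C; used crude at once
Reagents that add atoms: thionyl chloride, O=S(Cl)Cl
Why: Chlorination through the chlorosulfite with pyridine as acid scavenger; the very electron-rich benzylic chloride self-condenses under acid, so it is kept cold and taken straight into step 8.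

Step 8
Reactants: 11 4-[4-(benzyloxy)-3-methoxyphenyl]-1-[3-methoxy-4-(triisopropylsilyloxy)phenyl]-3-methylbutan-1-one; 14 2,4,5-trimethoxybenzyl chloride
Product: 16 4-[4-(benzyloxy)-3-methoxyphenyl]-1-[3-methoxy-4-(triisopropylsilyloxy)phenyl]-3-methyl-2-(2,4,5-trimethoxybenzyl)butan-1-one (diastereomer mixture), via lithium enolate 15 (not isolated)
Conditions: LiN(SiMe3)2, THF, −78 °C; then 14, DMPU, −78 → 0 °C
Reagents that add atoms: none
Why: The aryl ketone can enolise only toward C6, so a single enolate forms and is C-benzylated by the reactive benzylic chloride (SN2 enolate alkylation), making the C5–C6 bond without any cationic intermediate. The C6 stereocentre is formed without control, which does not matter because C6 and C7 both become sp2 in step 12.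

Step 9
Reactants: 16 4-[4-(benzyloxy)-3-methoxyphenyl]-1-[3-methoxy-4-(triisopropylsilyloxy)phenyl]-3-methyl-2-(2,4,5-trimethoxybenzyl)butan-1-one
Product: 17 4-(4-hydroxy-3-methoxyphenyl)-1-[3-methoxy-4-(triisopropylsilyloxy)phenyl]-3-methyl-2-(2,4,5-trimethoxybenzyl)butan-1-one (diastereomer mixture)
Conditions: H2 (1 atm), Pd/C, EtOAc, rt
Reagents that add atoms: none
Why: Hydrogenolysis of the aryl benzyl ether frees the one phenol that is to be oxidised; the hindered, electron-rich aryl ketone and the silyl ether should be inert at ambient pressure in a neutral solvent.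

Step 10
Reactants: 17 4-(4-hydroxy-3-methoxyphenyl)-1-[3-methoxy-4-(triisopropylsilyloxy)phenyl]-3-methyl-2-(2,4,5-trimethoxybenzyl)butan-1-one
Product: 19 [4-(4-hydroxy-3-methoxyphenyl)-5,6,8-trimethoxy-3-methyl-1,2,3,4-tetrahydronaphthalen-2-yl][3-methoxy-4-(triisopropylsilyloxy)phenyl]methanone (diastereomer mixture), via quinone methide 18 (not isolated)
Conditions: graphite anode, Pt cathode, undivided cell, constant current (2.1 F/mol), 2,6-lutidine, Bu4NBF4, (CF3)2CHOH, rt
Reagents that add atoms: none
Why: Proposed new method: anodic conversion of 4-alkylphenols into para-quinone methides is established with oxygen nucleophiles as traps, and chemical oxidants such as DDQ are known to close 4-hydroxyphenyl diarylbutanes to aryltetralins, but the electrochemical version with an intramolecular arene as the trap is not. Lutidine-assisted proton-coupled oxidation of the only free phenol of 17 should give the phenoxyl radical and, after a second electron, the phenoxonium ion, which loses the C8 proton to give quinone methide 18; the released protons are reduced to H2 at the cathode. The fluorinated alcohol hydrogen-bonds to the dienone oxygen, raises the electrophilicity of C8 and is too weak a nucleophile to intercept it, so C8a of the trimethoxyphenyl ring, the only free position ortho to its tether, attacks C8 in a six-membered Friedel–Crafts alkylation (6-exo-trig at the quinone methide), and rearomatisation returns the phenol. Chemoselectivity for the phenol rests on the base-assisted, low-potential oxidation, on the second guaiacyl ring being silylated and acyl-substituted and therefore much harder to oxidise, and on stopping at about 2 F per mole. Site selectivity between the two possible six-membered closures is secured by the C9 carbonyl, which makes the ring on that arm an aryl ketone deactivated at both positions ortho to the chain, while the methylene-linked trimethoxyphenyl ring keeps its nucleophilicity. The new C8 stereocentre is set under substrate control relative to C7 (aryl expected trans to the methyl group and pseudoaxial to avoid the peri methoxy group), but its configuration is immaterial because C6, C7 and C8 all become sp2 in step 12.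

Step 11
Reactants: 19 [4-(4-hydroxy-3-methoxyphenyl)-5,6,8-trimethoxy-3-methyl-1,2,3,4-tetrahydronaphthalen-2-yl][3-methoxy-4-(triisopropylsilyloxy)phenyl]methanone
Product: 21 (4-acetoxy-3-methoxyphenyl)[4-(4-acetoxy-3-methoxyphenyl)-5,6,8-trimethoxy-3-methyl-1,2,3,4-tetrahydronaphthalen-2-yl]methanone (diastereomer mixture), via bis-phenol 20 (not isolated)
Conditions: Bu4NF, THF, 0 °C; then Ac2O, Et3N, DMAP (cat.), 0 °C → rt
Reagents that add atoms: acetic anhydride, CC(=O)OC(C)=O
Why: Fluoride cleaves the silyl ether (the para-acyl phenoxide is a good leaving group) and both phenolic oxygens are acetylated in the same flask. Two aryl acetates make both guaiacyl rings electron-poor for the oxidations in steps 12 and 14.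

Step 12
Reactants: 21 (4-acetoxy-3-methoxyphenyl)[4-(4-acetoxy-3-methoxyphenyl)-5,6,8-trimethoxy-3-methyl-1,2,3,4-tetrahydronaphthalen-2-yl]methanone
Product: 22 8-(4-acetoxy-3-methoxyphenyl)-6-(4-acetoxy-3-methoxybenzoyl)-1,2,4-trimethoxy-7-methylnaphthalene
Conditions: DDQ (2.2 equiv), 1,4-dioxane, 90 °C
Reagents that add atoms: none
Why: DDQ dehydrogenation of a tetralin by two hydride abstraction/proton loss sequences, starting at the benzylic positions C5 and C8 that the trimethoxyarene activates. With C9 as a carbonyl there is no diarylmethane C–H for the oxidant to attack, and all three stereocentres disappear.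

Step 13
Reactants: 22 8-(4-acetoxy-3-methoxyphenyl)-6-(4-acetoxy-3-methoxybenzoyl)-1,2,4-trimethoxy-7-methylnaphthalene
Product: 23 8-(4-acetoxy-3-methoxyphenyl)-6-(4-acetoxy-3-methoxybenzyl)-1,2,4-trimethoxy-7-methylnaphthalene
Conditions: Et3SiH, BF3·OEt2, CH2Cl2/MeCN, 0 °C → rt
Reagents that add atoms: none
Why: Ionic hydrogenation of a diaryl ketone: the activated carbonyl takes hydride from the silane, the carbinol ionises to a diarylmethyl cation stabilised through the C2 and C4 methoxy groups of the naphthalene, and a second hydride gives the methylene. Aryl acetates and aryl methyl ethers tolerate these conditions.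

Step 14
Reactants: 23 8-(4-acetoxy-3-methoxyphenyl)-6-(4-acetoxy-3-methoxybenzyl)-1,2,4-trimethoxy-7-methylnaphthalene
Product: 24 8-(4-acetoxy-3-methoxyphenyl)-6-(4-acetoxy-3-methoxybenzyl)-2-methoxy-7-methyl-1,4-naphthoquinone
Conditions: (NH4)2Ce(NO3)6, MeCN/H2O, 0 °C
Reagents that add atoms: water, O
Why: Oxidative demethylation of a 1,4-dimethoxyarene by tetravalent cerium: two one-electron oxidations with attack of water at C1 and C4 expel two molecules of methanol and give the para-quinone with the C2 methoxy group retained. The tri-ether ring is by far the most easily oxidised part of 23, and the acetates keep the guaiacyl rings and C9 out of reach.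

Step 15
Reactants: 24 8-(4-acetoxy-3-methoxyphenyl)-6-(4-acetoxy-3-methoxybenzyl)-2-methoxy-7-methyl-1,4-naphthoquinone
Product: 25 larreantin, 8-(4-hydroxy-3-methoxyphenyl)-6-(4-hydroxy-3-methoxybenzyl)-2-methoxy-7-methyl-1,4-naphthoquinone
Conditions: TsOH·H2O (cat.), MeOH, rt → 40 °C
Reagents that add atoms: none
Why: Acid-catalysed transesterification of the two aryl acetates with methanol. Any exchange at the vinylogous ester C2–OMe is degenerate in methanol, and an acid with a non-nucleophilic counter-ion avoids the hydroxide, amine or phenoxide chemistry that would damage the quinone.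

## Compound list

1 | 4-(benzyloxy)-3-methoxybenzyl alcohol | COc1cc(CO)ccc1OCc1ccccc1 | starting material
2 | 4-(benzyloxy)-3-methoxybenzyl chloride | COc1cc(CCl)ccc1OCc1ccccc1 | intermediate
3 | methyl (E)-but-2-enoate (methyl crotonate) | C/C=C/C(=O)OC | starting material
4 | [4-(benzyloxy)-3-methoxybenzyl]magnesium chloride | COc1cc(C[Mg]Cl)ccc1OCc1ccccc1 | intermediate (not isolated)
5 | 4-[4-(benzyloxy)-3-methoxyphenyl]-1-methoxy-3-methyl-1-(trimethylsilyloxy)but-1-ene (racemic, alkene geometry not defined) | COC(O[Si](C)(C)C)=CC(C)Cc1ccc(OCc2ccccc2)c(OC)c1 | intermediate (not isolated)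
6 | methyl 4-[4-(benzyloxy)-3-methoxyphenyl]-3-methylbutanoate (racemic) | COC(=O)CC(C)Cc1ccc(OCc2ccccc2)c(OC)c1 | intermediate
7 | 4-[4-(benzyloxy)-3-methoxyphenyl]-N-methoxy-N,3-dimethylbutanamide (racemic) | CON(C)C(=O)CC(C)Cc1ccc(OCc2ccccc2)c(OC)c1 | intermediate
8 | 4-bromo-2-methoxyphenol | COc1cc(Br)ccc1O | starting material
9 | (4-bromo-2-methoxyphenoxy)triisopropylsilane | COc1cc(Br)ccc1O[Si](C(C)C)(C(C)C)C(C)C | intermediate
10 | [3-methoxy-4-(triisopropylsilyloxy)phenyl]lithium | COc1cc([Li])ccc1O[Si](C(C)C)(C(C)C)C(C)C | intermediate (not isolated)
11 | 4-[4-(benzyloxy)-3-methoxyphenyl]-1-[3-methoxy-4-(triisopropylsilyloxy)phenyl]-3-methylbutan-1-one (racemic) | COc1cc(C(=O)CC(C)Cc2ccc(OCc3ccccc3)c(OC)c2)ccc1O[Si](C(C)C)(C(C)C)C(C)C | intermediate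
12 | 2,4,5-trimethoxybenzaldehyde | COc1cc(OC)c(C=O)cc1OC | starting material
13 | 2,4,5-trimethoxybenzyl alcohol | COc1cc(OC)c(CO)cc1OC | intermediate
14 | 2,4,5-trimethoxybenzyl chloride | COc1cc(OC)c(CCl)cc1OC | intermediate
15 | lithium enolate of 11, lithium 4-[4-(benzyloxy)-3-methoxyphenyl]-1-[3-methoxy-4-(triisopropylsilyloxy)phenyl]-3-methylbut-1-en-1-olate | COc1cc(C(O[Li])=CC(C)Cc2ccc(OCc3ccccc3)c(OC)c2)ccc1O[Si](C(C)C)(C(C)C)C(C)C | intermediate (not isolated)
16 | 4-[4-(benzyloxy)-3-methoxyphenyl]-1-[3-methoxy-4-(triisopropylsilyloxy)phenyl]-3-methyl-2-(2,4,5-trimethoxybenzyl)butan-1-one (diastereomer mixture) | COc1cc(C(=O)C(Cc2cc(OC)c(OC)cc2OC)C(C)Cc2ccc(OCc3ccccc3)c(OC)c2)ccc1O[Si](C(C)C)(C(C)C)C(C)C | intermediate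
17 | 4-(4-hydroxy-3-methoxyphenyl)-1-[3-methoxy-4-(triisopropylsilyloxy)phenyl]-3-methyl-2-(2,4,5-trimethoxybenzyl)butan-1-one (diastereomer mixture) | COc1cc(C(=O)C(Cc2cc(OC)c(OC)cc2OC)C(C)Cc2ccc(O)c(OC)c2)ccc1O[Si](C(C)C)(C(C)C)C(C)C | intermediate
18 | 2-methoxy-4-{4-[3-methoxy-4-(triisopropylsilyloxy)phenyl]-2-methyl-4-oxo-3-(2,4,5-trimethoxybenzyl)butylidene}cyclohexa-2,5-dien-1-one (para-quinone methide, geometry not defined) | COC1=CC(=CC(C)C(Cc2cc(OC)c(OC)cc2OC)C(=O)c2ccc(O[Si](C(C)C)(C(C)C)C(C)C)c(OC)c2)C=CC1=O | intermediate (not isolated)
19 | [4-(4-hydroxy-3-methoxyphenyl)-5,6,8-trimethoxy-3-methyl-1,2,3,4-tetrahydronaphthalen-2-yl][3-methoxy-4-(triisopropylsilyloxy)phenyl]methanone (diastereomer mixture) | COc1cc(OC)c2c(c1OC)C(c1ccc(O)c(OC)c1)C(C)C(C(=O)c1ccc(O[Si](C(C)C)(C(C)C)C(C)C)c(OC)c1)C2 | intermediate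
20 | (4-hydroxy-3-methoxyphenyl)[4-(4-hydroxy-3-methoxyphenyl)-5,6,8-trimethoxy-3-methyl-1,2,3,4-tetrahydronaphthalen-2-yl]methanone (diastereomer mixture) | COc1cc(OC)c2c(c1OC)C(c1ccc(O)c(OC)c1)C(C)C(C(=O)c1ccc(O)c(OC)c1)C2 | intermediate (not isolated)
21 | (4-acetoxy-3-methoxyphenyl)[4-(4-acetoxy-3-methoxyphenyl)-5,6,8-trimethoxy-3-methyl-1,2,3,4-tetrahydronaphthalen-2-yl]methanone (diastereomer mixture) | COc1cc(OC)c2c(c1OC)C(c1ccc(OC(C)=O)c(OC)c1)C(C)C(C(=O)c1ccc(OC(C)=O)c(OC)c1)C2 | intermediate
22 | 8-(4-acetoxy-3-methoxyphenyl)-6-(4-acetoxy-3-methoxybenzoyl)-1,2,4-trimethoxy-7-methylnaphthalene | COc1cc(OC)c2cc(C(=O)c3ccc(OC(C)=O)c(OC)c3)c(C)c(-c3ccc(OC(C)=O)c(OC)c3)c2c1OC | intermediate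
23 | 8-(4-acetoxy-3-methoxyphenyl)-6-(4-acetoxy-3-methoxybenzyl)-1,2,4-trimethoxy-7-methylnaphthalene | COc1cc(OC)c2cc(Cc3ccc(OC(C)=O)c(OC)c3)c(C)c(-c3ccc(OC(C)=O)c(OC)c3)c2c1OC | intermediate
24 | 8-(4-acetoxy-3-methoxyphenyl)-6-(4-acetoxy-3-methoxybenzyl)-2-methoxy-7-methyl-1,4-naphthoquinone | COC1=CC(=O)c2cc(Cc3ccc(OC(C)=O)c(OC)c3)c(C)c(-c3ccc(OC(C)=O)c(OC)c3)c2C1=O | intermediate
25 | larreantin, 8-(4-hydroxy-3-methoxyphenyl)-6-(4-hydroxy-3-methoxybenzyl)-2-methoxy-7-methyl-1,4-naphthoquinone | COC1=CC(=O)c2cc(Cc3ccc(O)c(OC)c3)c(C)c(-c3ccc(O)c(OC)c3)c2C1=O | target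

## Step count and risk assessment

Total: 15 steps. Longest linear sequence: 12 steps (1 → 2 → 6 → 7 → 11 → 16 → 17 → 19 → 21 → 22 → 23 → 24 → 25). Steps 4 and 6–7 are side branches.

**Step 10 (key step, proposed new method).** The most likely failures are:
- dimerisation of the phenoxyl radical (C–C or C–O coupling at the free ortho position) before the second electron is removed;
- capture of the quinone methide by the C9 carbonyl oxygen or by adventitious nucleophiles instead of by the hindered C8a position;
- tautomerisation of the quinone methide to the styrene, followed by over-oxidation, if ring closure is slow.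

All three stem from the modest nucleophilicity of C8a, which is activated by only one ortho methoxy group and flanked on both sides.

Fallback with known chemistry, setting out from 17 and returning at 19: DDQ in CH2Cl2/MeOH at 0 °C oxidises the 4-hydroxybenzylic position chemically, and methanol captures the quinone methide to give the C8 methyl ether, 4-(4-hydroxy-3-methoxyphenyl)-4-methoxy-1-[3-methoxy-4-(triisopropylsilyloxy)phenyl]-3-methyl-2-(2,4,5-trimethoxybenzyl)butan-1-one F1. BF3·OEt2 in CH2Cl2 at low temperature then re-ionises this benzylic ether to the para-hydroxybenzylic cation, which closes onto C8a by the established acid-mediated Friedel–Crafts route to aryltetralins and gives 19. The oxidation and the C–C bond formation are thereby separated and can be optimised independently.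

**Step 2.** Homocoupling of the electron-rich benzylic chloride during magnesium insertion and competing 1,2-addition of the benzylic Grignard reagent to the ester are the likely losses.

Fallback, setting out from 8 and returning at 6: the C8–aryl bond is made instead of C7–C8. Benzylation of 8 (BnBr, K2CO3, DMF) gives 1-(benzyloxy)-4-bromo-2-methoxybenzene F2. Hydroboration of commercial methyl 3-methylbut-3-enoate with 9-BBN gives the primary alkylborane, methyl 4-(9-borabicyclo[3.3.1]nonan-9-yl)-3-methylbutanoate F3. B-alkyl Suzuki–Miyaura coupling of F2 with F3 (Pd(dppf)Cl2, K3PO4, THF/DMF) then delivers 6.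

**Step 8.** Self-condensation of the labile chloride 14 may outrun C-alkylation of the hindered enolate, and proton transfer or O-alkylation may erode conversion.

Fallback, setting out from 11 and 12 and returning at 17: aldol addition of enolate 15 to aldehyde 12 gives the β-hydroxy ketone, 4-[4-(benzyloxy)-3-methoxyphenyl]-2-[hydroxy(2,4,5-trimethoxyphenyl)methyl]-1-[3-methoxy-4-(triisopropylsilyloxy)phenyl]-3-methylbutan-1-one F4. Acetylation (Ac2O, DMAP) gives the β-acetoxy ketone, 4-[4-(benzyloxy)-3-methoxyphenyl]-2-[3-methoxy-4-(triisopropylsilyloxy)benzoyl]-3-methyl-1-(2,4,5-trimethoxyphenyl)butyl acetate F5. Base-induced elimination with DBU then gives the benzylidene ketone, 4-[4-(benzyloxy)-3-methoxyphenyl]-1-[3-methoxy-4-(triisopropylsilyloxy)phenyl]-3-methyl-2-(2,4,5-trimethoxybenzylidene)butan-1-one F6. Hydrogenation over Pd/C saturates the C5=C6 bond and cleaves the benzyl ether in the same operation to give 17, so that 13, 14 and 16 are bypassed.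

**Step 13.** The diarylmethyl cation may alkylate the electron-rich C3 position of a second naphthalene before the silane delivers hydride. The reduction may also stall at the carbinol stage, because the neighbouring C7 methyl group twists the carbonyl out of conjugation.

Fallback, setting out from 22 and returning at 23: heterogeneous hydrogenolysis (H2, Pd/C, EtOAc/AcOH) reduces the ketone to the diaryl carbinol, 8-(4-acetoxy-3-methoxyphenyl)-6-[(4-acetoxy-3-methoxyphenyl)(hydroxy)methyl]-1,2,4-trimethoxy-7-methylnaphthalene F7, and cleaves its benzylic C–O bond on the metal surface without a free cation in solution.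

**Step 14.** Attack of water at C2 instead of the peri-hindered C1 (ortho-quinone formation) and oxidation at the C9 methylene by excess tetravalent cerium are the likely side processes.

Fallback, setting out from 23 and returning at 24: anodic oxidation in methanol under neutral conditions (LiClO4, 2,6-lutidine) converts the 1,4-dimethoxyarene into the quinone bis(dimethyl ketal), 8-(4-acetoxy-3-methoxyphenyl)-6-(4-acetoxy-3-methoxybenzyl)-1,1,2,4,4-pentamethoxy-7-methyl-1,4-dihydronaphthalene F8. Dilute aqueous acid hydrolyses F8 to 24, so the product is never exposed to an excess of a strong one-electron oxidant.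

## Further compounds

F1 | step 10 | 4-(4-hydroxy-3-methoxyphenyl)-4-methoxy-1-[3-methoxy-4-(triisopropylsilyloxy)phenyl]-3-methyl-2-(2,4,5-trimethoxybenzyl)butan-1-one (diastereomer mixture) | COc1cc(C(=O)C(Cc2cc(OC)c(OC)cc2OC)C(C)C(OC)c2ccc(O)c(OC)c2)ccc1O[Si](C(C)C)(C(C)C)C(C)C
F2 | step 2 | 1-(benzyloxy)-4-bromo-2-methoxybenzene | COc1cc(Br)ccc1OCc1ccccc1
F3 | step 2 | methyl 4-(9-borabicyclo[3.3.1]nonan-9-yl)-3-methylbutanoate | COC(=O)CC(C)CB1C2CCCC1CCC2
F4 | step 8 | 4-[4-(benzyloxy)-3-methoxyphenyl]-2-[hydroxy(2,4,5-trimethoxyphenyl)methyl]-1-[3-methoxy-4-(triisopropylsilyloxy)phenyl]-3-methylbutan-1-one (diastereomer mixture) | COc1cc(C(=O)C(C(O)c2cc(OC)c(OC)cc2OC)C(C)Cc2ccc(OCc3ccccc3)c(OC)c2)ccc1O[Si](C(C)C)(C(C)C)C(C)C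
F5 | step 8 | 4-[4-(benzyloxy)-3-methoxyphenyl]-2-[3-methoxy-4-(triisopropylsilyloxy)benzoyl]-3-methyl-1-(2,4,5-trimethoxyphenyl)butyl acetate (diastereomer mixture) | COc1cc(C(=O)C(C(OC(C)=O)c2cc(OC)c(OC)cc2OC)C(C)Cc2ccc(OCc3ccccc3)c(OC)c2)ccc1O[Si](C(C)C)(C(C)C)C(C)C
F6 | step 8 | 4-[4-(benzyloxy)-3-methoxyphenyl]-1-[3-methoxy-4-(triisopropylsilyloxy)phenyl]-3-methyl-2-(2,4,5-trimethoxybenzylidene)butan-1-one (alkene geometry not defined) | COc1cc(C(=O)C(=Cc2cc(OC)c(OC)cc2OC)C(C)Cc2ccc(OCc3ccccc3)c(OC)c2)ccc1O[Si](C(C)C)(C(C)C)C(C)C
F7 | step 13 | 8-(4-acetoxy-3-methoxyphenyl)-6-[(4-acetoxy-3-methoxyphenyl)(hydroxy)methyl]-1,2,4-trimethoxy-7-methylnaphthalene (racemic) | COc1cc(OC)c2cc(C(O)c3ccc(OC(C)=O)c(OC)c3)c(C)c(-c3ccc(OC(C)=O)c(OC)c3)c2c1OC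
F8 | step 14 | 8-(4-acetoxy-3-methoxyphenyl)-6-(4-acetoxy-3-methoxybenzyl)-1,1,2,4,4-pentamethoxy-7-methyl-1,4-dihydronaphthalene | COC1=CC(OC)(OC)c2cc(Cc3ccc(OC(C)=O)c(OC)c3)c(C)c(-c3ccc(OC(C)=O)c(OC)c3)c2C1(OC)OC
A1 | alternative 1 | methyl 4-[4-(benzyloxy)-3-methoxybenzyl]-2-iodobenzoate | COC(=O)c1ccc(Cc2ccc(OCc3ccccc3)c(OC)c2)cc1I
A2 | alternative 1 | iodomethane | CI
A3 | alternative 1 | 4-(benzyloxy)-3-methoxyphenylboronic acid | COc1cc(B(O)O)ccc1OCc1ccccc1
A4 | alternative 1 | methyl 2-(4-benzyloxy-3-methoxyphenyl)-4-(4-benzyloxy-3-methoxybenzyl)-3-methylbenzoate | COC(=O)c1ccc(Cc2ccc(OCc3ccccc3)c(OC)c2)c(C)c1-c1ccc(OCc2ccccc2)c(OC)c1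
A5 | alternative 2 | (4-benzyloxy-3-methoxyphenyl)(2,3,5-trimethoxyphenyl)[2,2-dichloro-3-(4-benzyloxy-3-methoxybenzyl)-1-methylcyclopropyl]methanol | COc1cc(OC)c(OC)c(C(O)(c2ccc(OCc3ccccc3)c(OC)c2)C2(C)C(Cc3ccc(OCc4ccccc4)c(OC)c3)C2(Cl)Cl)c1
A6 | alternative 2 | 8-(4-benzyloxy-3-methoxyphenyl)-6-(4-benzyloxy-3-methoxybenzyl)-5-chloro-1,2,4-trimethoxy-7-methylnaphthalene | COc1cc(OC)c2c(Cl)c(Cc3ccc(OCc4ccccc4)c(OC)c3)c(C)c(-c3ccc(OCc4ccccc4)c(OC)c3)c2c1OC
A7 | alternative 3 | 2-diazo-1-[2-(4-benzyloxy-3-methoxyphenyl)-4-(4-benzyloxy-3-methoxybenzyl)-3-methylphenyl]ethanone | [N-]=[N+]=CC(=O)c1ccc(Cc2ccc(OCc3ccccc3)c(OC)c2)c(C)c1-c1ccc(OCc2ccccc2)c(OC)c1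
A8 | alternative 3 | methoxyacetylene | COC#C
A9 | alternative 3 | 5-(4-benzyloxy-3-methoxyphenyl)-7-(4-benzyloxy-3-methoxybenzyl)-3-methoxy-6-methyl-1-naphthol | COc1cc(O)c2cc(Cc3ccc(OCc4ccccc4)c(OC)c3)c(C)c(-c3ccc(OCc4ccccc4)c(OC)c3)c2c1
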